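**Plan**

Numbering: eudesmane (ring A = C1–C5 and C10, ring B = C5–C10; methyl C14 on C10, methyl C15 on C4, isopropyl on C7).
Cuts: first the ester C–O bond at O6, then C4–C15, then C2–C3 and C1–C2 of ring A, and last the two ring B bonds C5–C6 and C9–C10 in one Diels–Alder step.
Enabling feature: on ring B the quaternary C10 (with C14), the ring-fusion C5–H and the oxygen-bearing C6 are neighbours, with O6 on the same face as C4 and C1 on the opposite face; endo [4+2] addition of an (E)-1-silyloxydiene to an (E)-trisubstituted keto ester alkene gives just this arrangement.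
Forward: ring B from diene 9 (C6–C9 with the isopropyl group) and dienophile 12 (C3, C4, C5, C10, C14, C1); then C7=C8 hydrogenation, one-carbon homologation at C1, aldol condensation to ring A, methyl addition at C4, desilylation and acylation of O6.
Stereochemistry: C5, C6 and C10 from the cycloaddition (relative from the two alkene geometries and endo addition, absolute from a chiral oxazaborolidinium catalyst); C7 from hydrogenation anti to O6 and C14; C4 from equatorial methyl addition to the ring A ketone.

Key step: step 5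

Assumption: the catalyst is used as the enantiomer that exposes the enone face leading to the (5S,6S,10R) adduct 13.

**Route**

Step 1
Reactants: 1 isovaleraldehyde; 2 cyclohexylamine
Product: 3 N-cyclohexyl-3-methylbutan-1-imine
Conditions: Et2O, MgSO4, 0 → 23 °C; distil
Reagents that add atoms: none
Why: Condensation of an aldehyde with a primary amine (imine formation) over a drying agent is fast and gives the aldimine that makes a directed aldol possible.

Step 2
Reactants: 3 N-cyclohexyl-3-methylbutan-1-imine; 4 acetaldehyde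
Product: 8 (E)-2-(propan-2-yl)but-2-enal, via lithiated imine 5 (not isolated), via hydroxy imine 6 (not isolated), via hydroxy aldehyde 7 (not isolated)
Conditions: LiN(i-Pr)2, THF, −78 → 0 °C; 4, −78 °C; then aq. oxalic acid, reflux
Reagents that add atoms: water, O
Why: Directed aldol condensation through a metalated aldimine: the amide base removes the C2 proton of 3, the aza-enolate 5 adds to acetaldehyde without self-condensation of either aldehyde, and hot aqueous oxalic acid hydrolyses the imine and dehydrates the aldol to the conjugated enal, whose alkene geometry is erased in step 3 and therefore does not matter.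

Step 3
Reactants: 8 (E)-2-(propan-2-yl)but-2-enal
Product: 9 (1E)-2-(propan-2-yl)-1-[(triisopropylsilyl)oxy]buta-1,3-diene
Conditions: TIPSOTf, Et3N, Et2O, 0 → 23 °C
Reagents that add atoms: triisopropylsilyl trifluoromethanesulfonate, CC(C)[Si](OS(=O)(=O)C(F)(F)F)(C(C)C)C(C)C
Why: Silylation of the carbonyl oxygen and removal of a γ-proton by the amine (vinylogous silyl enol ether formation) turns the enal into the 1-silyloxydiene; the s-trans enal conformer that reacts leaves oxygen trans to the vinyl group, i.e. the (1E) isomer that can adopt the s-cis diene form, and a minor (1Z) isomer would be inert in step 5.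

Step 4
Reactants: 10 methylglyoxal (40% aqueous); 11 methyl 2-(triphenylphosphoranylidene)propanoate
Product: 12 methyl (E)-2-methyl-4-oxopent-2-enoate
Conditions: CH2Cl2, 0 → 23 °C
Reagents that add atoms: none
Why: Wittig olefination with a stabilised α-methyl ylide takes place at the aldehyde carbonyl only and should give the (E)-trisubstituted alkene with the ester trans to the acetyl group.

Step 5
Reactants: 9 (1E)-2-(propan-2-yl)-1-[(triisopropylsilyl)oxy]buta-1,3-diene (1.5 equiv); 12 methyl (E)-2-methyl-4-oxopent-2-enoate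
Product: 13 methyl (1R,5S,6S)-6-acetyl-1-methyl-4-(propan-2-yl)-5-[(triisopropylsilyl)oxy]cyclohex-3-ene-1-carboxylate
Conditions: 3,3-diphenyl-1-(2-methylphenyl)tetrahydro-1H,3H-pyrrolo[1,2-c][1,3,2]oxazaborole protonated by HNTf2 (20 mol%; enantiomer chosen for the drawn configuration of 13), CH2Cl2, −78 → −40 °C
Reagents that add atoms: none
Why: The cationic boron centre of the protonated oxazaborolidine binds the ketone oxygen of 12, the more Lewis-basic of its two carbonyl groups, which lowers the LUMO and puts its largest coefficient on C10, β to the ketone; the unsubstituted diene terminus C9, which has the largest HOMO coefficient of the 1-silyloxydiene, bonds there first in a concerted but asynchronous [4+2] cycloaddition and the C5–C6 bond follows. The closest known reaction type is the chiral-Lewis-acid-catalysed enantioselective Diels–Alder reaction of 1-silyloxydienes with β-acylacrylates, of which this α-methyl case is a more hindered member. Ring B is closed by an intermolecular [4+2] cycloaddition, suprafacial on both partners, which forms C9–C10 and C5–C6 in one step. At C10 and C5 the trans relation of C1 and C4 is the (E) geometry of 12 carried over stereospecifically; at C6 the (1E) geometry of 9 together with the endo position of the boron-bound acetyl group places O6 cis to C4; the absolute configuration of all three centres is set by the catalyst, whose aryl groups screen one face of the bound enone. The step needs orientation by the ketone and not the ester, acetyl-endo and not ester-endo addition, and one enantioface: the first two follow from Lewis-acid binding at the ketone alone and from the steric match of the CH2 terminus C9 with the fully substituted C10, the third from the catalyst, and the triisopropylsilyl group is chosen because it resists silyl transfer to the counter-ion, which would start an achiral background reaction.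

Step 6
Reactants: 13 methyl (1R,5S,6S)-6-acetyl-1-methyl-4-(propan-2-yl)-5-[(triisopropylsilyl)oxy]cyclohex-3-ene-1-carboxylate
Product: 14 methyl (1R,2S,3R,4S)-2-acetyl-1-methyl-4-(propan-2-yl)-3-[(triisopropylsilyl)oxy]cyclohexane-1-carboxylate
Conditions: H2 (5 bar), PtO2, EtOAc, 23 °C
Reagents that add atoms: none
Why: Heterogeneous syn hydrogenation of the trisubstituted alkene should occur on the α face, because the β face is screened by the allylic silyloxy group (pseudoaxial to escape A(1,2) strain with the isopropyl group) and by the C14 methyl group, which places H7 α and the isopropyl group cis to O6; any reduction of the ketone is harmless since step 7 reduces it in any case.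

Step 7
Reactants: 14 methyl (1R,2S,3R,4S)-2-acetyl-1-methyl-4-(propan-2-yl)-3-[(triisopropylsilyl)oxy]cyclohexane-1-carboxylate
Product: 15 {2-(1-hydroxyethyl)-1-methyl-4-(propan-2-yl)-3-[(triisopropylsilyl)oxy]cyclohexyl}methanol (ring centres as in 14; carbinol carbon C4 as a mixture of epimers)
Conditions: LiAlH4, THF, 0 °C
Reagents that add atoms: none
Why: LiAlH4 reduction of ester and ketone together avoids having to tell the two carbonyl groups apart; the extra carbinol centre is oxidised again in step 8, so its configuration is irrelevant.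

Step 8
Reactants: 15 {2-(1-hydroxyethyl)-1-methyl-4-(propan-2-yl)-3-[(triisopropylsilyl)oxy]cyclohexyl}methanol
Product: 17 (1R,2S,3R,4S)-2-acetyl-1-methyl-4-(propan-2-yl)-3-[(triisopropylsilyl)oxy]cyclohexane-1-carbaldehyde, via bis(alkoxysulfonium) salt 16 (not isolated)
Conditions: (COCl)2, DMSO, CH2Cl2, −78 °C; then i-Pr2NEt, −78 → 0 °C
Reagents that add atoms: none
Why: Swern oxidation activates both hydroxyl groups as alkoxysulfonium ions before the base is added, so the 1,4-diol goes to the keto aldehyde without passing through a lactol that could be oxidised to a lactone; the aldehyde has no α-hydrogen and the hindered base at low temperature should leave C5 unchanged.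

Step 9
Reactants: 17 (1R,2S,3R,4S)-2-acetyl-1-methyl-4-(propan-2-yl)-3-[(triisopropylsilyl)oxy]cyclohexane-1-carbaldehyde
Product: 18 1-{6-(2-methoxyethenyl)-6-methyl-3-(propan-2-yl)-2-[(triisopropylsilyl)oxy]cyclohexyl}ethan-1-one (ring centres as in 17; E/Z mixture at the enol ether)
Conditions: MeOCH2PPh3Cl, KN(SiMe3)2, THF, 0 °C; then 17, −78 → 0 °C
Reagents that add atoms: (methoxymethyl)triphenylphosphonium chloride, COC[P+](c1ccccc1)(c1ccccc1)c1ccccc1.[Cl-]
Why: Wittig olefination with methoxymethylenetriphenylphosphorane at low temperature should take the aldehyde in preference to the more hindered and less electrophilic methyl ketone and adds C2 as an enol ether, whose E/Z mixture converges in step 10.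

Step 10
Reactants: 18 1-{6-(2-methoxyethenyl)-6-methyl-3-(propan-2-yl)-2-[(triisopropylsilyl)oxy]cyclohexyl}ethan-1-one
Product: 21 (5S,6R,7S,10S)-6-[(triisopropylsilyl)oxy]-15-noreudesm-2-en-4-one, via keto aldehyde 19 (not isolated), via aldol 20 (not isolated)
Conditions: 1 M HCl, THF, 23 °C; then piperidine, AcOH, PhMe, 60 °C
Reagents that add atoms: none
Why: Acid hydrolysis of the enol ether frees the C2 aldehyde, and amine–acid-catalysed intramolecular aldol condensation, a 6-(enolendo)-exo-trig closure that is the only ring size open to this 1,5-keto aldehyde, bonds the acetyl methyl carbon C3 to C2 and dehydrates to the cyclohexenone of ring A under buffered conditions meant to spare C5 and the β-silyloxy ketone.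

Step 11
Reactants: 21 (5S,6R,7S,10S)-6-[(triisopropylsilyl)oxy]-15-noreudesm-2-en-4-one
Product: 22 (5S,6R,7S,10R)-6-[(triisopropylsilyl)oxy]-15-noreudesman-4-one
Conditions: H2 (1 atm), Pd/C, EtOAc, 23 °C
Reagents that add atoms: none
Why: Catalytic hydrogenation of the conjugated disubstituted alkene over Pd/C under neutral conditions saturates C2–C3, creates no stereocentre and leaves the trans ring fusion alone.

Step 12
Reactants: 22 (5S,6R,7S,10R)-6-[(triisopropylsilyl)oxy]-15-noreudesman-4-one
Product: 23 (4S,5S,6R,7S,10R)-6-[(triisopropylsilyl)oxy]eudesman-4-ol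
Conditions: MeMgBr, CeCl3, THF, −78 → 0 °C
Reagents that add atoms: methylmagnesium bromide, C[Mg]Br
Why: 1,2-Addition of the methylcerium reagent formed from MeMgBr and CeCl3 suppresses enolisation and β-elimination, and the nucleophile should enter on the equatorial α trajectory because the axial β one is blocked by the syn-axial C14 methyl and 6β-silyloxy groups, which gives the 4α-methyl 4β-hydroxy (4S) centre.

Step 13
Reactants: 23 (4S,5S,6R,7S,10R)-6-[(triisopropylsilyl)oxy]eudesman-4-ol
Product: 24 (4S,5S,6R,7S,10R)-eudesmane-4,6-diol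
Conditions: TBAF, THF, 60 °C
Reagents that add atoms: none
Why: Fluoride-induced desilylation removes the hindered secondary silyl ether; the diol carries no group sensitive to warm basic fluoride, and a silyl shift to O4 would end in the same product.

Step 14
Reactants: 25 3-hydroxycinnamic acid
Product: 27 (E)-3-{3-[(tert-butyldimethylsilyl)oxy]phenyl}prop-2-enoic acid, via bis-silyl compound 26 (not isolated)
Conditions: TBSCl, imidazole, DMF, 23 °C; then AcOH–THF–H2O, 23 °C
Reagents that add atoms: tert-butyldimethylsilyl chloride, CC(C)(C)[Si](C)(C)Cl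
Why: Silylation of both acidic hydroxyl groups followed by selective hydrolysis of the labile silyl ester leaves the phenol masked as an aryl silyl ether and the carboxylic acid free.

Step 15
Reactants: 27 (E)-3-{3-[(tert-butyldimethylsilyl)oxy]phenyl}prop-2-enoic acid; 24 (4S,5S,6R,7S,10R)-eudesmane-4,6-diol
Product: 29 (4S,5S,6R,7S,10R)-4-hydroxyeudesman-6-yl (E)-3-{3-[(tert-butyldimethylsilyl)oxy]phenyl}prop-2-enoate, via mixed anhydride 28 (not isolated)
Conditions: 2,4,6-Cl3C6H2COCl, Et3N, THF, 23 °C; then 24, DMAP, PhMe, 23 → 60 °C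
Reagents that add atoms: none
Why: Yamaguchi esterification: the mixed anhydride and DMAP give an acylpyridinium ion reactive enough for the hindered axial secondary 6β-hydroxyl, whereas the tertiary 4-hydroxyl does not react and the (E)-alkene is untouched.

Step 16
Reactants: 29 (4S,5S,6R,7S,10R)-4-hydroxyeudesman-6-yl (E)-3-{3-[(tert-butyldimethylsilyl)oxy]phenyl}prop-2-enoate
Product: 30 (4S,5S,6R,7S,10R)-4-hydroxyeudesman-6-yl (E)-3-(3-hydroxyphenyl)prop-2-enoate (target; 4β-OH, 5α-H, 6β-O, 7α-H, 10β-methyl)
Conditions: TBAF, AcOH, THF, 0 °C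
Reagents that add atoms: none
Why: Aryl silyl ethers are cleaved by acetic-acid-buffered fluoride far faster than the hindered cinnamate is attacked, so the phenol is set free without ester cleavage or acyl shift.

**Compound list**

1 | isovaleraldehyde (3-methylbutanal) | CC(C)CC=O | starting material
2 | cyclohexylamine | NC1CCCCC1 | starting material
3 | N-cyclohexyl-3-methylbutan-1-imine | CC(C)C/C=N/C1CCCCC1 | intermediate
4 | acetaldehyde | CC=O | starting material
5 | lithiated imine, lithium N-cyclohexyl-N-(3-methylbut-1-en-1-yl)amide | [Li]N(C=CC(C)C)C1CCCCC1 | intermediate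
6 | hydroxy imine, 3-[(cyclohexylimino)methyl]-4-methylpentan-2-ol (diastereomer mixture, present as its lithium alkoxide before the acid is added) | CC(O)C(C=NC1CCCCC1)C(C)C | intermediate
7 | hydroxy aldehyde, 2-(1-hydroxyethyl)-3-methylbutanal | CC(O)C(C=O)C(C)C | intermediate
8 | (E)-2-(propan-2-yl)but-2-enal | C/C=C(/C=O)C(C)C | intermediate
9 | (1E)-2-(propan-2-yl)-1-[(triisopropylsilyl)oxy]buta-1,3-diene | C=C/C(C(C)C)=C/O[Si](C(C)C)(C(C)C)C(C)C | intermediate
10 | methylglyoxal (2-oxopropanal) | CC(=O)C=O | starting material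
11 | methyl 2-(triphenylphosphoranylidene)propanoate | COC(=O)C(C)=P(c1ccccc1)(c1ccccc1)c1ccccc1 | starting material
12 | methyl (E)-2-methyl-4-oxopent-2-enoate | CC(=O)/C=C(\C)C(=O)OC | intermediate
13 | methyl (1R,5S,6S)-6-acetyl-1-methyl-4-(propan-2-yl)-5-[(triisopropylsilyl)oxy]cyclohex-3-ene-1-carboxylate | CC(C)C1=CC[C@@](C)(C(=O)OC)[C@H](C(C)=O)[C@@H]1O[Si](C(C)C)(C(C)C)C(C)C | intermediate
14 | methyl (1R,2S,3R,4S)-2-acetyl-1-methyl-4-(propan-2-yl)-3-[(triisopropylsilyl)oxy]cyclohexane-1-carboxylate | CC(C)[C@@H]1CC[C@@](C)(C(=O)OC)[C@H](C(C)=O)[C@@H]1O[Si](C(C)C)(C(C)C)C(C)C | intermediate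
15 | {2-(1-hydroxyethyl)-1-methyl-4-(propan-2-yl)-3-[(triisopropylsilyl)oxy]cyclohexyl}methanol, ring centres as in 14, epimers at the hydroxyethyl carbon | CC(C)[C@@H]1CC[C@@](C)(CO)[C@H](C(C)O)[C@@H]1O[Si](C(C)C)(C(C)C)C(C)C | intermediate
16 | bis(alkoxysulfonium) salt, both oxygens of 15 carrying a dimethylsulfonium group, dichloride | CC(C)[C@@H]1CC[C@@](C)(CO[S+](C)C)[C@H](C(C)O[S+](C)C)[C@@H]1O[Si](C(C)C)(C(C)C)C(C)C.[Cl-].[Cl-] | intermediate
17 | (1R,2S,3R,4S)-2-acetyl-1-methyl-4-(propan-2-yl)-3-[(triisopropylsilyl)oxy]cyclohexane-1-carbaldehyde | CC(C)[C@@H]1CC[C@@](C)(C=O)[C@H](C(C)=O)[C@@H]1O[Si](C(C)C)(C(C)C)C(C)C | intermediate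
18 | 1-{6-(2-methoxyethenyl)-6-methyl-3-(propan-2-yl)-2-[(triisopropylsilyl)oxy]cyclohexyl}ethan-1-one, ring centres as in 17, E/Z mixture | CC(C)[C@@H]1CC[C@@](C)(C=COC)[C@H](C(C)=O)[C@@H]1O[Si](C(C)C)(C(C)C)C(C)C | intermediate
19 | keto aldehyde, {2-acetyl-1-methyl-4-(propan-2-yl)-3-[(triisopropylsilyl)oxy]cyclohexyl}acetaldehyde, ring centres as in 17 | CC(C)[C@@H]1CC[C@@](C)(CC=O)[C@H](C(C)=O)[C@@H]1O[Si](C(C)C)(C(C)C)C(C)C | intermediate
20 | aldol, 2-hydroxy-6β-[(triisopropylsilyl)oxy]-15-noreudesman-4-one (5α-H, 7α-H, 10β-methyl; epimers at C2) | CC(C)[C@@H]1CC[C@@]2(C)CC(O)CC(=O)[C@@H]2[C@@H]1O[Si](C(C)C)(C(C)C)C(C)C | intermediate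
21 | (5S,6R,7S,10S)-6-[(triisopropylsilyl)oxy]-15-noreudesm-2-en-4-one, i.e. (4aS,7S,8R,8aS)-4a-methyl-7-(propan-2-yl)-8-[(triisopropylsilyl)oxy]-4a,5,6,7,8,8a-hexahydronaphthalen-1(4H)-one | CC(C)[C@@H]1CC[C@@]2(C)CC=CC(=O)[C@@H]2[C@@H]1O[Si](C(C)C)(C(C)C)C(C)C | intermediate
22 | (5S,6R,7S,10R)-6-[(triisopropylsilyl)oxy]-15-noreudesman-4-one, i.e. (4aR,7S,8R,8aS)-4a-methyl-7-(propan-2-yl)-8-[(triisopropylsilyl)oxy]octahydronaphthalen-1(2H)-one | CC(C)[C@@H]1CC[C@@]2(C)CCCC(=O)[C@@H]2[C@@H]1O[Si](C(C)C)(C(C)C)C(C)C | intermediate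
23 | (4S,5S,6R,7S,10R)-6-[(triisopropylsilyl)oxy]eudesman-4-ol | CC(C)[C@@H]1CC[C@@]2(C)CCC[C@](C)(O)[C@@H]2[C@@H]1O[Si](C(C)C)(C(C)C)C(C)C | intermediate
24 | (4S,5S,6R,7S,10R)-eudesmane-4,6-diol, i.e. (1S,4aR,7S,8R,8aS)-1,4a-dimethyl-7-(propan-2-yl)decahydronaphthalene-1,8-diol | CC(C)[C@@H]1CC[C@@]2(C)CCC[C@](C)(O)[C@@H]2[C@@H]1O | intermediate
25 | 3-hydroxycinnamic acid | O=C(O)/C=C/c1cccc(O)c1 | starting material
26 | bis-silyl compound, tert-butyldimethylsilyl (E)-3-{3-[(tert-butyldimethylsilyl)oxy]phenyl}prop-2-enoate | CC(C)(C)[Si](C)(C)OC(=O)/C=C/c1cccc(O[Si](C)(C)C(C)(C)C)c1 | intermediate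
27 | (E)-3-{3-[(tert-butyldimethylsilyl)oxy]phenyl}prop-2-enoic acid | O=C(O)/C=C/c1cccc(O[Si](C)(C)C(C)(C)C)c1 | intermediate
28 | mixed anhydride of 27 with 2,4,6-trichlorobenzoic acid | O=C(/C=C/c1cccc(O[Si](C)(C)C(C)(C)C)c1)OC(=O)c1c(Cl)cc(Cl)cc1Cl | intermediate
29 | (4S,5S,6R,7S,10R)-4-hydroxyeudesman-6-yl (E)-3-{3-[(tert-butyldimethylsilyl)oxy]phenyl}prop-2-enoate | CC(C)[C@@H]1CC[C@@]2(C)CCC[C@](C)(O)[C@@H]2[C@@H]1OC(=O)/C=C/c1cccc(O[Si](C)(C)C(C)(C)C)c1 | intermediate
30 | (4S,5S,6R,7S,10R)-4-hydroxyeudesman-6-yl (E)-3-(3-hydroxyphenyl)prop-2-enoate, i.e. (1R,2S,4aR,8S,8aS)-8-hydroxy-4a,8-dimethyl-2-(propan-2-yl)decahydronaphthalen-1-yl ester | CC(C)[C@@H]1CC[C@@]2(C)CCC[C@](C)(O)[C@@H]2[C@@H]1OC(=O)/C=C/c1cccc(O)c1 | target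

**Count and risks**

Total steps: 16. Longest linear sequence: 14 (steps 1–3, 5–13, 15, 16).

Step 5. What may go wrong: slow bond formation at the fully substituted C10, loss of the silyl group from the dienol ether under the strong Lewis acid, and incomplete discrimination of the two enone faces. Fallback: absolute control by the catalyst is given up. Compounds 9 and 12 are combined with Me2AlCl in CH2Cl2 at −78 °C, which keeps the two substrate-controlled selectivities (orientation by the ketone, acetyl endo) and should give the racemic adduct F1. Preparative chromatography of F1 on a chiral stationary phase (cellulose tris(3,5-dimethylphenylcarbamate)) separates the enantiomers and returns the route to 13.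

Step 10. What may go wrong: β-elimination of the silanol from the β-silyloxy ketone and epimerisation at C5 under the aldol conditions. Fallback: ring A is closed by enolate alkylation at the saturated oxidation level. Setting out from 18, treatment with 1 M HCl alone gives keto aldehyde 19, which is isolated this time. NaBH4 in MeOH at −78 °C reduces only the aldehyde and gives the hydroxy ketone F2. I2, PPh3 and imidazole convert it into the iodo ketone F3. LiN(i-Pr)2 at −78 °C then forms the kinetic enolate at the acetyl methyl group, which displaces iodide in a 6-(enolendo)-exo-tet closure and joins the route at 22 without passing through the enone.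

Step 15. What may go wrong: the acylation of the axial 6β-hydroxyl, crowded by the C14 methyl group, the 4β-hydroxyl and the isopropyl group, may be too slow for the bulky mixed anhydride. Fallback: the cinnamate is built on the alcohol in two stages. Setting out from 24, acylation with diethylphosphonoacetic acid and dicyclohexylcarbodiimide, which proceeds through the small and very electrophilic phosphonoketene, gives the phosphonoacetate F4. Horner–Wadsworth–Emmons olefination of F4 with commercial 3-hydroxybenzaldehyde (LiCl, DBU, MeCN) forms the (E)-alkene and arrives directly at 30.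

**Further compounds**

F1 | step 5 | racemic methyl (1R*,5S*,6S*)-6-acetyl-1-methyl-4-(propan-2-yl)-5-[(triisopropylsilyl)oxy]cyclohex-3-ene-1-carboxylate | CC(C)C1=CC[C@@](C)(C(=O)OC)[C@H](C(C)=O)[C@@H]1O[Si](C(C)C)(C(C)C)C(C)C.CC(C)C1=CC[C@](C)(C(=O)OC)[C@@H](C(C)=O)[C@H]1O[Si](C(C)C)(C(C)C)C(C)C
F2 | step 10 | hydroxy ketone, 1-{6-(2-hydroxyethyl)-6-methyl-3-(propan-2-yl)-2-[(triisopropylsilyl)oxy]cyclohexyl}ethan-1-one, ring centres as in 17 | CC(C)[C@@H]1CC[C@@](C)(CCO)[C@H](C(C)=O)[C@@H]1O[Si](C(C)C)(C(C)C)C(C)C
F3 | step 10 | iodo ketone, 1-{6-(2-iodoethyl)-6-methyl-3-(propan-2-yl)-2-[(triisopropylsilyl)oxy]cyclohexyl}ethan-1-one, ring centres as in 17 | CC(C)[C@@H]1CC[C@@](C)(CCI)[C@H](C(C)=O)[C@@H]1O[Si](C(C)C)(C(C)C)C(C)C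
F4 | step 15 | phosphonoacetate, (4S,5S,6R,7S,10R)-4-hydroxyeudesman-6-yl 2-(diethoxyphosphoryl)acetate | CC(C)[C@@H]1CC[C@@]2(C)CCC[C@](C)(O)[C@@H]2[C@@H]1OC(=O)CP(=O)(OCC)OCC
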